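**Retrosynthetic overview**
- The last C–C bond is the CH=CH four carbons out from the lactone: Julia–Kocienski olefination of ylidenebutenolide aldehyde 29 with ring A dienynyl benzothiazolyl sulfone 37, then desilylation.
- The strategy rests on the butenolide ring (O1, carbonyl C2, C3 carrying the (E)-vinyl arm to ring B, C4–H, ylidene carbon C5). It is a 2,3,5-trisubstituted furan at a higher oxidation level, so 2-trimethylsilylfuran 22 is opened by singlet oxygen and re-closed to hydroxybutenolide 25, which is dehydrated to the (Z)-ylidene lactone.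
- Furan 22 comes from 3-bromofuran (silylated at C2, allylated at C5 with a five-carbon stub from prenol) and ring B vinylstannane 11 by Stille coupling at C3.
- Rings A and B both come from (4R,6R)-actinol through one enol triflate 4; the ring B triol is set by hydroxyl-directed epoxidation and anti hydrolysis.
- Ring order: both carbocycles and the furan are bought. The only lasting ring closure is the lactone in step 15; the epoxide of step 5 and the endoperoxide of step 15 are transient.

Key step: step 15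

Remark: 25 is formed and used as a mixture of the two epimers at the hemiketal carbon C5, which becomes trigonal in step 16. Ring atoms are numbered C1–C6 (ring A) and C1'–C6' (ring B) in the carotenoid sense.

**Step 1**
Reactants: 1 (4R,6R)-actinol
Product: 2 (4R,6R)-4-(tert-butyldimethylsilyloxy)-2,2,6-trimethylcyclohexan-1-one
Conditions: TBSCl, imidazole, DMF, rt
Reagents that add atoms: tert-butyldimethylsilyl chloride, CC(C)(C)[Si](C)(C)Cl
Why: Imidazole-promoted silylation protects the only hydroxyl so that the ketone can be enolised in step 2, and the carbinol stereocentre (C3 of ring A and C3' of ring B in the target) is not involved.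

**Step 2**
Reactants: 2 silylated actinol
Product: 4 (R)-4-(tert-butyldimethylsilyloxy)-2,6,6-trimethylcyclohex-1-en-1-yl trifluoromethanesulfonate, via lithium enolate 3 (not isolated)
Conditions: LDA, THF, −78 °C; PhNTf2, −78 °C → rt
Reagents that add atoms: N-phenylbis(trifluoromethanesulfonimide), O=S(=O)(N(c1ccccc1)S(=O)(=O)C(F)(F)F)C(F)(F)F
Why: Enolate O-triflation; C2 is quaternary, so only the C1–C6 enolate can form and one tetrasubstituted enol triflate should result, the C6 stereocentre being erased on purpose.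

**Step 3**
Reactants: 4 enol triflate; 5 trimethylsilylacetylene
Product: 6 (R)-tert-butyldimethyl{[3,5,5-trimethyl-4-(trimethylsilylethynyl)cyclohex-3-en-1-yl]oxy}silane
Conditions: Pd(PPh3)4 (cat.), CuI (cat.), i-Pr2NH, DMF, rt
Reagents that add atoms: none
Why: Sonogashira coupling of a vinyl triflate with a terminal alkyne proceeds at room temperature and leaves the remote silyloxy stereocentre untouched.

**Step 4**
Reactants: 6 bis-silylated enyne
Product: 7 (R)-4-ethynyl-3,5,5-trimethylcyclohex-3-en-1-ol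
Conditions: TBAF, THF, 0 °C → rt
Reagents that add atoms: none
Why: Fluoride cleaves the alkynyl C–Si bond and the O–Si bond together (desilylation), freeing the homoallylic hydroxyl that has to direct step 5.

**Step 5**
Reactants: 7 hydroxy enyne
Product: 8 (1S,3S,6S)-6-ethynyl-1,5,5-trimethyl-7-oxabicyclo[4.1.0]heptan-3-ol (epoxide oxygen cis to the hydroxyl)
Conditions: VO(acac)2 (cat.), t-BuOOH (decane), PhH, rt
Reagents that add atoms: tert-butyl hydroperoxide, CC(C)(C)OO
Why: Hydroxyl-directed vanadium-catalysed epoxidation of a cyclohex-3-en-1-ol: the alkoxide bound to vanadium delivers the peroxide oxygen to its own face, so the C5'–C6' epoxide should form cis to the C3' hydroxyl, which fixes both new stereocentres relative to the actinol-derived one.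

**Step 6**
Reactants: 8 syn-epoxy alcohol
Product: 9 (1S,2R,4S)-1-ethynyl-2,6,6-trimethylcyclohexane-1,2,4-triol
Conditions: HClO4 (cat., aq.), THF/H2O, 0 °C → rt
Reagents that add atoms: water, O
Why: Acid-catalysed epoxide hydrolysis with anti opening: water should attack C5' with inversion, because C6' is neopentylic and deactivated by the ethynyl group and because attack at C5' is the trans-diaxial (Fürst–Plattner) opening that keeps the C3' hydroxyl equatorial, so the 5',6'-trans-diol with the C6' oxygen retained results.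

**Step 7**
Reactants: 9 triol
Product: 10 (1S,2R,4S)-4-(tert-butyldimethylsilyloxy)-1-ethynyl-2,6,6-trimethylcyclohexane-1,2-diol
Conditions: TBSCl, imidazole, DMF, 0 °C → rt
Reagents that add atoms: tert-butyldimethylsilyl chloride, CC(C)(C)[Si](C)(C)Cl
Why: Silylation with TBSCl and imidazole discriminates between the secondary hydroxyl and the two hindered tertiary hydroxyls.

**Step 8**
Reactants: 10 silylated ethynyl diol
Product: 11 (1R,2R,4S)-4-(tert-butyldimethylsilyloxy)-2,6,6-trimethyl-1-[(E)-2-(tributylstannyl)ethenyl]cyclohexane-1,2-diol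
Conditions: Bu3SnH, PdCl2(PPh3)2 (cat.), THF, 0 °C → rt
Reagents that add atoms: tributyltin hydride, CCCC[SnH](CCCC)CCCC
Why: Palladium-catalysed syn-hydrostannation of a terminal alkyne places tin on the terminal carbon, away from the fully substituted carbinol centre, and should give the (E)-vinylstannane.

**Step 9**
Reactants: 12 3-bromofuran
Product: 14 (3-bromofuran-2-yl)trimethylsilane, via 3-bromo-2-lithiofuran 13 (not isolated)
Conditions: LDA, THF, −78 °C; TMSCl, −78 °C → rt
Reagents that add atoms: chlorotrimethylsilane, C[Si](C)(C)Cl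
Why: Directed lithiation: LDA removes the C2 proton flanked by ring oxygen and bromine without bromine–lithium exchange, and the furyllithium is C-silylated.

**Step 10**
Reactants: 15 prenol (3-methylbut-2-en-1-ol)
Product: 16 tert-butyldimethyl[(3-methylbut-2-en-1-yl)oxy]silane
Conditions: TBSCl, imidazole, CH2Cl2, rt
Reagents that add atoms: tert-butyldimethylsilyl chloride, CC(C)(C)[Si](C)(C)Cl
Why: Routine silylation of a primary allylic alcohol gives an ether that survives the organolithium chemistry of step 13.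

**Step 11**
Reactants: 16 prenyl silyl ether
Product: 17 (E)-4-(tert-butyldimethylsilyloxy)-2-methylbut-2-en-1-ol
Conditions: SeO2 (cat.), t-BuOOH, CH2Cl2, rt
Reagents that add atoms: selenium dioxide (oxygen carrier), O=[Se]=O; tert-butyl hydroperoxide (terminal oxidant), CC(C)(C)OO
Why: Selenium dioxide allylic oxidation (ene reaction then [2,3]-sigmatropic shift) hydroxylates the methyl group trans to the chain of a trisubstituted alkene and so should give the (E)-allylic alcohol.

**Step 12**
Reactants: 17 (E)-allylic alcohol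
Product: 19 (E)-(4-bromo-3-methylbut-2-en-1-yloxy)(tert-butyl)dimethylsilane, via allylic mesylate 18 (not isolated)
Conditions: MsCl, Et3N, THF, −40 °C; LiBr, 0 °C
Reagents that add atoms: lithium bromide, [Li+].[Br-]
Why: Mesylation and SN2 displacement by bromide convert the allylic alcohol into the bromide without touching the silyl ether or the alkene geometry.

**Step 13**
Reactants: 14 3-bromo-2-silylfuran; 19 allylic bromide
Product: 21 {3-bromo-5-[(E)-4-(tert-butyldimethylsilyloxy)-2-methylbut-2-en-1-yl]furan-2-yl}trimethylsilane, via 5-lithiofuran 20 (not isolated)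
Conditions: LDA, THF, −78 °C; 19, −78 → 0 °C
Reagents that add atoms: none
Why: With C2 blocked by silicon, LDA removes the only remaining α-proton (C5) at −78 °C, where bromine migration is slow, and the furyllithium is alkylated at the primary allylic carbon in an SN2 reaction.

**Step 14**
Reactants: 21 allylated bromofuran; 11 ring B vinylstannane
Product: 22 (1R,2R,4S)-4-(tert-butyldimethylsilyloxy)-1-[(E)-2-{5-[(E)-4-(tert-butyldimethylsilyloxy)-2-methylbut-2-en-1-yl]-2-(trimethylsilyl)furan-3-yl}ethenyl]-2,6,6-trimethylcyclohexane-1,2-diol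
Conditions: Pd(PPh3)4 (10 mol %), toluene, 100 °C, degassed, dark
Reagents that add atoms: none
Why: Stille coupling: oxidative addition of zerovalent palladium into the furan C3–Br bond, tin-to-palladium transfer of the alkenyl group with retention of the (E)-geometry and reductive elimination, under neutral conditions that tolerate the free tertiary hydroxyls and the C–Si bond.

**Step 15**
Reactants: 22 silylfuran
Product: 25 3-[(E)-2-((1R,2R,4S)-4-(tert-butyldimethylsilyloxy)-1,2-dihydroxy-2,6,6-trimethylcyclohexyl)ethenyl]-5-hydroxy-5-[(E)-4-(tert-butyldimethylsilyloxy)-2-methylbut-2-en-1-yl]furan-2(5H)-one, via furan endoperoxide 23 (not isolated), via trimethylsilyl 4-oxo-2-enoate 24 (not isolated)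
Conditions: O2, TPP (cat.), hν (visible), CH2Cl2, −78 °C; then H2O, THF, rt
Reagents that add atoms: dioxygen, O=O
Why: Sensitised singlet oxygen adds across C2 and C5 of the electron-rich furan in a [4+2] cycloaddition to give the 2,3,7-trioxabicyclo[2.2.1]heptene 23. In 23 the trimethylsilyl group shifts from C2 to the neighbouring peroxide oxygen while the O–O bond and the C5–O(bridge) bond break, so the silylated carbon becomes the carboxyl carbon of silyl (Z)-4-oxo-2-enoate 24 and C5 a ketone, and hydrolysis at silicon frees the acid. The closest known reaction type is the photooxygenation of 2-trimethylsilylfurans to γ-hydroxybutenolides, in which the silicon-bearing carbon ends as the lactone carbonyl. The lactone ring (O1–C2–C3–C4–C5) closes by 5-exo-trig addition of the carboxyl oxygen to the C5 ketone, the (Z)-alkene inherited from the furan holding the two groups within reach. The only new stereocentre is the hemiketal carbon C5, which is not controlled and need not be, since it becomes trigonal in step 16. The step needs regioselectivity between the two furan α-carbons, secured by the silyl group, and chemoselectivity for the furan over the trisubstituted side-chain alkene, the arm alkene and the tertiary allylic alcohol, secured by the much faster [4+2] addition of the silylfuran at −78 °C and by stopping at one equivalent of oxygen uptake.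

**Step 16**
Reactants: 25 hydroxybutenolide
Product: 27 (5Z)-3-[(E)-2-((1R,2R,4S)-4-(tert-butyldimethylsilyloxy)-1,2-dihydroxy-2,6,6-trimethylcyclohexyl)ethenyl]-5-[(2E)-4-(tert-butyldimethylsilyloxy)-2-methylbut-2-en-1-ylidene]furan-2(5H)-one, via 5-acetoxybutenolide 26 (not isolated)
Conditions: Ac2O, pyridine, rt → 40 °C
Reagents that add atoms: none
Why: Acetylation of the hemiketal hydroxyl and loss of acetic acid towards the allylic CH2 (dehydrative enol lactonisation) should give the ylidenebutenolide as the more stable (Z)-isomer, since the ylidene bond can equilibrate under the conditions, while the tertiary ring hydroxyls are not acylated without an acyl-transfer catalyst.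

**Step 17**
Reactants: 27 bis-silylated ylidenebutenolide
Product: 28 (5Z)-3-[(E)-2-((1R,2R,4S)-4-(tert-butyldimethylsilyloxy)-1,2-dihydroxy-2,6,6-trimethylcyclohexyl)ethenyl]-5-[(2E)-4-hydroxy-2-methylbut-2-en-1-ylidene]furan-2(5H)-one
Conditions: HF·pyridine, pyridine, THF, 0 °C
Reagents that add atoms: none
Why: Buffered HF·pyridine cleaves the unhindered primary allylic silyl ether much faster than the secondary cyclohexyl silyl ether (selective desilylation).

**Step 18**
Reactants: 28 primary allylic alcohol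
Product: 29 (2E,4Z)-4-{4-[(E)-2-((1R,2R,4S)-4-(tert-butyldimethylsilyloxy)-1,2-dihydroxy-2,6,6-trimethylcyclohexyl)ethenyl]-5-oxofuran-2(5H)-ylidene}-3-methylbut-2-enal
Conditions: MnO2, CH2Cl2, rt, dark
Reagents that add atoms: none
Why: MnO2 oxidises only the allylic (dienylic) primary alcohol to the aldehyde and leaves the tertiary hydroxyls and the double-bond geometries alone.

**Step 19**
Reactants: 4 enol triflate; 30 (E)-3-methylpent-2-en-4-yn-1-ol
Product: 31 (R,E)-5-[4-(tert-butyldimethylsilyloxy)-2,6,6-trimethylcyclohex-1-en-1-yl]-3-methylpent-2-en-4-yn-1-ol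
Conditions: Pd(PPh3)4 (cat.), CuI (cat.), i-Pr2NH, DMF, rt
Reagents that add atoms: none
Why: Sonogashira coupling of the vinyl triflate with the terminal enyne brings in the (E)-trisubstituted double bond ready-made, and the free primary hydroxyl is tolerated.

**Step 20**
Reactants: 31 ring A enynol; 32 ethyl (triphenylphosphoranylidene)acetate
Product: 34 ethyl (2E,4E)-7-[(R)-4-(tert-butyldimethylsilyloxy)-2,6,6-trimethylcyclohex-1-en-1-yl]-5-methylhepta-2,4-dien-6-ynoate, via enynal 33 (not isolated)
Conditions: MnO2, 32, CH2Cl2, rt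
Reagents that add atoms: none
Why: Tandem MnO2 oxidation–Wittig olefination: the allylic alcohol is oxidised to the enynal, which is trapped in the flask by the stabilised ylide to give the (E)-enoate.

**Step 21**
Reactants: 34 dienynoate
Product: 35 (2E,4E)-7-[(R)-4-(tert-butyldimethylsilyloxy)-2,6,6-trimethylcyclohex-1-en-1-yl]-5-methylhepta-2,4-dien-6-yn-1-ol
Conditions: DIBAL-H, CH2Cl2, −78 °C; Rochelle salt work-up
Reagents that add atoms: none
Why: DIBAL-H reduces the conjugated ester to the allylic alcohol by 1,2-reduction without touching the alkyne or the silyl ether.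

**Step 22**
Reactants: 35 dienynol
Product: 36 2-{[(2E,4E)-7-((R)-4-(tert-butyldimethylsilyloxy)-2,6,6-trimethylcyclohex-1-en-1-yl)-5-methylhepta-2,4-dien-6-yn-1-yl]sulfanyl}-1,3-benzothiazole
Conditions: 2-mercaptobenzothiazole, PPh3, DIAD, THF, 0 °C
Reagents that add atoms: 2-mercaptobenzothiazole, Sc1nc2ccccc2s1
Why: Mitsunobu reaction of the primary allylic alcohol with the acidic thiol gives the S-alkylated benzothiazole by SN2 displacement.

**Step 23**
Reactants: 36 benzothiazolyl sulfide
Product: 37 2-{[(2E,4E)-7-((R)-4-(tert-butyldimethylsilyloxy)-2,6,6-trimethylcyclohex-1-en-1-yl)-5-methylhepta-2,4-dien-6-yn-1-yl]sulfonyl}-1,3-benzothiazole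
Conditions: (NH4)6Mo7O24·4H2O (cat.), 30% H2O2, EtOH, 0 °C → rt
Reagents that add atoms: hydrogen peroxide, OO
Why: Molybdate-catalysed oxidation with hydrogen peroxide takes the sulfide to the sulfone and should be chemoselective for sulfur over the conjugated dienyne.

**Step 24**
Reactants: 37 ring A sulfone; 29 butenolide aldehyde
Product: 39 3,3'-bis(tert-butyldimethylsilyl) ether of the target, via sodium sulfonyl carbanion 38 (not isolated)
Conditions: NaHMDS added to 37 and 29, THF, −78 °C → rt; then PhH, rt, dark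
Reagents that add atoms: none
Why: Julia–Kocienski olefination: the sulfonyl carbanion adds to the aldehyde, the benzothiazole migrates from sulfur to oxygen (Smiles rearrangement) and SO2 and benzothiazolone are expelled, and any Z isomer at the new disubstituted bond should relax to E on standing in benzene, under conditions too mild to move the trisubstituted double bonds or the (Z)-ylidene.

**Step 25**
Reactants: 39 bis-silyl ether
Product: 40 target, (5Z)-3-[(E)-2-((1R,2R,4S)-1,2,4-trihydroxy-2,6,6-trimethylcyclohexyl)ethenyl]-5-[(2E,4E,6E,8E)-11-((R)-4-hydroxy-2,6,6-trimethylcyclohex-1-en-1-yl)-2,9-dimethylundeca-2,4,6,8-tetraen-10-yn-1-ylidene]furan-2(5H)-one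
Conditions: HF·pyridine, pyridine, THF, 0 °C → rt, dark
Reagents that add atoms: none
Why: Buffered HF·pyridine removes the two secondary silyl ethers (desilylation) under conditions mild enough for the polyene, the ylidenebutenolide and the tertiary allylic alcohol.

**Compound list**
1 | (4R,6R)-actinol, (4R,6R)-4-hydroxy-2,2,6-trimethylcyclohexan-1-one | CC1(C)C[C@H](O)C[C@@H](C)C1=O | starting material
2 | (4R,6R)-4-(tert-butyldimethylsilyloxy)-2,2,6-trimethylcyclohexan-1-one | CC1(C)C[C@H](O[Si](C)(C)C(C)(C)C)C[C@@H](C)C1=O | intermediate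
3 | lithium enolate of 2 (not isolated) | CC1=C(O[Li])C(C)(C)C[C@H](O[Si](C)(C)C(C)(C)C)C1 | intermediate
4 | (R)-4-(tert-butyldimethylsilyloxy)-2,6,6-trimethylcyclohex-1-en-1-yl trifluoromethanesulfonate | CC1=C(OS(=O)(=O)C(F)(F)F)C(C)(C)C[C@H](O[Si](C)(C)C(C)(C)C)C1 | intermediate
5 | trimethylsilylacetylene | C#C[Si](C)(C)C | starting material
6 | (R)-tert-butyldimethyl{[3,5,5-trimethyl-4-(trimethylsilylethynyl)cyclohex-3-en-1-yl]oxy}silane | CC1=C(C#C[Si](C)(C)C)C(C)(C)C[C@H](O[Si](C)(C)C(C)(C)C)C1 | intermediate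
7 | (R)-4-ethynyl-3,5,5-trimethylcyclohex-3-en-1-ol | CC1=C(C#C)C(C)(C)C[C@H](O)C1 | intermediate
8 | (1S,3S,6S)-6-ethynyl-1,5,5-trimethyl-7-oxabicyclo[4.1.0]heptan-3-ol | C#C[C@@]1(O2)C(C)(C)C[C@H](O)C[C@@]12C | intermediate
9 | (1S,2R,4S)-1-ethynyl-2,6,6-trimethylcyclohexane-1,2,4-triol | C#C[C@@]1(O)C(C)(C)C[C@H](O)C[C@@]1(C)O | intermediate
10 | (1S,2R,4S)-4-(tert-butyldimethylsilyloxy)-1-ethynyl-2,6,6-trimethylcyclohexane-1,2-diol | C#C[C@@]1(O)C(C)(C)C[C@H](O[Si](C)(C)C(C)(C)C)C[C@@]1(C)O | intermediate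
11 | (1R,2R,4S)-4-(tert-butyldimethylsilyloxy)-2,6,6-trimethyl-1-[(E)-2-(tributylstannyl)ethenyl]cyclohexane-1,2-diol | CCCC[Sn](CCCC)(CCCC)/C=C/[C@@]1(O)C(C)(C)C[C@H](O[Si](C)(C)C(C)(C)C)C[C@@]1(C)O | intermediate
12 | 3-bromofuran | Brc1ccoc1 | starting material
13 | 3-bromo-2-lithiofuran (not isolated) | [Li]c1occc1Br | intermediate
14 | (3-bromofuran-2-yl)trimethylsilane | C[Si](C)(C)c1occc1Br | intermediate
15 | prenol, 3-methylbut-2-en-1-ol | CC(C)=CCO | starting material
16 | tert-butyldimethyl[(3-methylbut-2-en-1-yl)oxy]silane | CC(C)=CCO[Si](C)(C)C(C)(C)C | intermediate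
17 | (E)-4-(tert-butyldimethylsilyloxy)-2-methylbut-2-en-1-ol | OC/C(C)=C/CO[Si](C)(C)C(C)(C)C | intermediate
18 | (E)-4-(tert-butyldimethylsilyloxy)-2-methylbut-2-en-1-yl methanesulfonate (not isolated) | CS(=O)(=O)OC/C(C)=C/CO[Si](C)(C)C(C)(C)C | intermediate
19 | (E)-(4-bromo-3-methylbut-2-en-1-yloxy)(tert-butyl)dimethylsilane | BrC/C(C)=C/CO[Si](C)(C)C(C)(C)C | intermediate
20 | [4-bromo-5-(trimethylsilyl)furan-2-yl]lithium (not isolated) | [Li]c1cc(Br)c([Si](C)(C)C)o1 | intermediate
21 | {3-bromo-5-[(E)-4-(tert-butyldimethylsilyloxy)-2-methylbut-2-en-1-yl]furan-2-yl}trimethylsilane | C[Si](C)(C)c1oc(C/C(C)=C/CO[Si](C)(C)C(C)(C)C)cc1Br | intermediate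
22 | 2-silyl-3-vinyl-5-allylfuran carrying ring B (name as in step 14) | C[Si](C)(C)c1oc(C/C(C)=C/CO[Si](C)(C)C(C)(C)C)cc1/C=C/[C@@]2(O)C(C)(C)C[C@H](O[Si](C)(C)C(C)(C)C)C[C@@]2(C)O | intermediate
23 | 2,5-endoperoxide of 22, a 2,3,7-trioxabicyclo[2.2.1]hept-5-ene (not isolated) | C[Si](C)(C)C12OOC(C/C(C)=C/CO[Si](C)(C)C(C)(C)C)(O1)C=C2/C=C/[C@@]3(O)C(C)(C)C[C@H](O[Si](C)(C)C(C)(C)C)C[C@@]3(C)O | intermediate
24 | trimethylsilyl (Z)-4-oxo-2-enoate from ring opening of 23 (not isolated) | C[Si](C)(C)OC(=O)/C(/C=C/[C@@]1(O)C(C)(C)C[C@H](O[Si](C)(C)C(C)(C)C)C[C@@]1(C)O)=C\C(=O)C/C(C)=C/CO[Si](C)(C)C(C)(C)C | intermediate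
25 | γ-hydroxybutenolide, hemiketal epimers (name as in step 15) | O=C1OC(O)(C/C(C)=C/CO[Si](C)(C)C(C)(C)C)C=C1/C=C/[C@@]2(O)C(C)(C)C[C@H](O[Si](C)(C)C(C)(C)C)C[C@@]2(C)O | intermediate
26 | 5-acetoxybutenolide from 25 (not isolated) | CC(=O)OC1(C/C(C)=C/CO[Si](C)(C)C(C)(C)C)OC(=O)C(/C=C/[C@@]2(O)C(C)(C)C[C@H](O[Si](C)(C)C(C)(C)C)C[C@@]2(C)O)=C1 | intermediate
27 | (Z)-ylidenebutenolide, bis-silyl ether (name as in step 16) | CC(C)(C)[Si](C)(C)OC/C=C(C)/C=C1C=C(/C=C/[C@@]2(O)C(C)(C)C[C@H](O[Si](C)(C)C(C)(C)C)C[C@@]2(C)O)C(=O)O/1 | intermediate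
28 | (Z)-ylidenebutenolide primary alcohol (name as in step 17) | OC/C=C(C)/C=C1C=C(/C=C/[C@@]2(O)C(C)(C)C[C@H](O[Si](C)(C)C(C)(C)C)C[C@@]2(C)O)C(=O)O/1 | intermediate
29 | (Z)-ylidenebutenolide aldehyde (name as in step 18) | O=C/C=C(C)/C=C1C=C(/C=C/[C@@]2(O)C(C)(C)C[C@H](O[Si](C)(C)C(C)(C)C)C[C@@]2(C)O)C(=O)O/1 | intermediate
30 | (E)-3-methylpent-2-en-4-yn-1-ol | C#C/C(C)=C/CO | starting material
31 | (R,E)-5-[4-(tert-butyldimethylsilyloxy)-2,6,6-trimethylcyclohex-1-en-1-yl]-3-methylpent-2-en-4-yn-1-ol | CC1=C(C#C/C(C)=C/CO)C(C)(C)C[C@H](O[Si](C)(C)C(C)(C)C)C1 | intermediate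
32 | ethyl (triphenylphosphoranylidene)acetate | CCOC(=O)C=P(c1ccccc1)(c1ccccc1)c1ccccc1 | starting material
33 | (R,E)-5-[4-(tert-butyldimethylsilyloxy)-2,6,6-trimethylcyclohex-1-en-1-yl]-3-methylpent-2-en-4-ynal (not isolated) | CC1=C(C#C/C(C)=C/C=O)C(C)(C)C[C@H](O[Si](C)(C)C(C)(C)C)C1 | intermediate
34 | ethyl (2E,4E)-7-[(R)-4-(tert-butyldimethylsilyloxy)-2,6,6-trimethylcyclohex-1-en-1-yl]-5-methylhepta-2,4-dien-6-ynoate | CC1=C(C#C/C(C)=C/C=C/C(=O)OCC)C(C)(C)C[C@H](O[Si](C)(C)C(C)(C)C)C1 | intermediate
35 | (2E,4E)-7-[(R)-4-(tert-butyldimethylsilyloxy)-2,6,6-trimethylcyclohex-1-en-1-yl]-5-methylhepta-2,4-dien-6-yn-1-ol | CC1=C(C#C/C(C)=C/C=C/CO)C(C)(C)C[C@H](O[Si](C)(C)C(C)(C)C)C1 | intermediate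
36 | benzothiazol-2-yl sulfide of 35 (name as in step 22) | CC1=C(C#C/C(C)=C/C=C/CSc2nc3ccccc3s2)C(C)(C)C[C@H](O[Si](C)(C)C(C)(C)C)C1 | intermediate
37 | benzothiazol-2-yl sulfone (name as in step 23) | CC1=C(C#C/C(C)=C/C=C/CS(=O)(=O)c2nc3ccccc3s2)C(C)(C)C[C@H](O[Si](C)(C)C(C)(C)C)C1 | intermediate
38 | sodium α-sulfonyl carbanion of 37 (not isolated) | CC1=C(C#C/C(C)=C/C=C/C([Na])S(=O)(=O)c2nc3ccccc3s2)C(C)(C)C[C@H](O[Si](C)(C)C(C)(C)C)C1 | intermediate
39 | 3,3'-bis(tert-butyldimethylsilyl) ether of the target | CC1=C(C#C/C(C)=C/C=C/C=C/C=C(C)/C=C2C=C(/C=C/[C@@]3(O)C(C)(C)C[C@H](O[Si](C)(C)C(C)(C)C)C[C@@]3(C)O)C(=O)O/2)C(C)(C)C[C@H](O[Si](C)(C)C(C)(C)C)C1 | intermediate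
40 | CNP0163979.1 (name as in step 25) | CC1=C(C#C/C(C)=C/C=C/C=C/C=C(C)/C=C2C=C(/C=C/[C@@]3(O)C(C)(C)C[C@H](O)C[C@@]3(C)O)C(=O)O/2)C(C)(C)C[C@H](O)C1 | target

**Step count**
Total: 25 steps. Longest linear sequence: 15 steps (steps 1–8, 14–18, 24, 25).

**Steps most likely to fail**

Step 14. Oxidative addition of zerovalent palladium into the C3–Br bond, which is electron-rich and flanked by the trimethylsilyl group, may be so slow that protodestannylation and homocoupling of the stannane take over. The fallback reverses the polarity so that oxidative addition happens at a vinyl iodide; it sets out from 11 and 21 and comes back at 22. Iododestannylation of 11 (I2, CH2Cl2, 0 °C) should give, with retention, (1R,2R,4S)-4-(tert-butyldimethylsilyloxy)-1-[(E)-2-iodoethenyl]-2,6,6-trimethylcyclohexane-1,2-diol F1. Bromine–lithium exchange on 21 (t-BuLi, THF, −78 °C) and trapping with 2-isopropoxy-4,4,5,5-tetramethyl-1,3,2-dioxaborolane should give 2-{5-[(E)-4-(tert-butyldimethylsilyloxy)-2-methylbut-2-en-1-yl]-2-(trimethylsilyl)furan-3-yl}-4,4,5,5-tetramethyl-1,3,2-dioxaborolane F2. Suzuki–Miyaura coupling of F1 with F2 (Pd(dppf)Cl2, aq. K3PO4, THF, 40 °C) then gives 22.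

Step 15. Oxidation may spread beyond the furan: ene reaction of singlet oxygen at the trisubstituted side-chain alkene, [4+2] addition across the exocyclic vinylfuran diene, or breakdown of the endoperoxide before the silyl shift. The fallback gives up furan oxidation and builds the ylidene lactone by aldol condensation; it sets out from 17 and 11 and comes back at 27. MnO2 oxidation of 17 should give (E)-4-(tert-butyldimethylsilyloxy)-2-methylbut-2-enal F3. Purchased 3-bromofuran-2(5H)-one F4 is silylated in the flask (TBSOTf, i-Pr2NEt, CH2Cl2, 0 °C) to 3-bromo-2-(tert-butyldimethylsilyloxy)furan F5, which should add through C5 to F3 (vinylogous Mukaiyama aldol reaction, promoted by the same silyl triflate) to give 3-bromo-5-[(E)-1,4-bis(tert-butyldimethylsilyloxy)-2-methylbut-2-en-1-yl]furan-2(5H)-one F6. DBU then eliminates silanol to (Z)-3-bromo-5-[(E)-4-(tert-butyldimethylsilyloxy)-2-methylbut-2-en-1-ylidene]furan-2(5H)-one F7. Stille coupling of this reactive, electron-poor vinyl bromide with 11 (Pd2(dba)3, AsPh3, NMP, rt) gives 27.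

Step 24. Poor E/Z control at the new double bond, together with base-induced degradation of the aldehyde (conjugate addition to, or opening of, the ylidene lactone by the amide base or the carbanion), may erode the coupling. The fallback is a Wittig olefination under neutral conditions; it sets out from 35 and comes back at 39. CBr4 and PPh3 (CH2Cl2, −20 °C) should convert 35 into (R)-tert-butyl{[4-((3E,5E)-7-bromo-3-methylhepta-3,5-dien-1-yn-1-yl)-3,5,5-trimethylcyclohex-3-en-1-yl]oxy}dimethylsilane F8. PPh3 (EtOAc, rt) should then give the corresponding triphenylphosphonium bromide F9. Heating F9 with 29 in 1,2-epoxybutane (which takes up HBr and so generates the ylide without added base), followed by equilibration in benzene at rt in the dark, should give 39.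

**Further compounds**
F1 | step 14 | (1R,2R,4S)-4-(tert-butyldimethylsilyloxy)-1-[(E)-2-iodoethenyl]-2,6,6-trimethylcyclohexane-1,2-diol | I/C=C/[C@@]1(O)C(C)(C)C[C@H](O[Si](C)(C)C(C)(C)C)C[C@@]1(C)O
F2 | step 14 | 2-{5-[(E)-4-(tert-butyldimethylsilyloxy)-2-methylbut-2-en-1-yl]-2-(trimethylsilyl)furan-3-yl}-4,4,5,5-tetramethyl-1,3,2-dioxaborolane | C[Si](C)(C)c1oc(C/C(C)=C/CO[Si](C)(C)C(C)(C)C)cc1B1OC(C)(C)C(C)(C)O1
F3 | step 15 | (E)-4-(tert-butyldimethylsilyloxy)-2-methylbut-2-enal | O=C/C(C)=C/CO[Si](C)(C)C(C)(C)C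
F4 | step 15 | 3-bromofuran-2(5H)-one (purchased) | O=C1OCC=C1Br
F5 | step 15 | 3-bromo-2-(tert-butyldimethylsilyloxy)furan | CC(C)(C)[Si](C)(C)Oc1occc1Br
F6 | step 15 | 3-bromo-5-[(E)-1,4-bis(tert-butyldimethylsilyloxy)-2-methylbut-2-en-1-yl]furan-2(5H)-one | O=C1OC(C(O[Si](C)(C)C(C)(C)C)/C(C)=C/CO[Si](C)(C)C(C)(C)C)C=C1Br
F7 | step 15 | (Z)-3-bromo-5-[(E)-4-(tert-butyldimethylsilyloxy)-2-methylbut-2-en-1-ylidene]furan-2(5H)-one | CC(C)(C)[Si](C)(C)OC/C=C(C)/C=C1C=C(Br)C(=O)O/1
F8 | step 24 | (R)-tert-butyl{[4-((3E,5E)-7-bromo-3-methylhepta-3,5-dien-1-yn-1-yl)-3,5,5-trimethylcyclohex-3-en-1-yl]oxy}dimethylsilane | CC1=C(C#C/C(C)=C/C=C/CBr)C(C)(C)C[C@H](O[Si](C)(C)C(C)(C)C)C1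
F9 | step 24 | {(2E,4E)-7-[(R)-4-(tert-butyldimethylsilyloxy)-2,6,6-trimethylcyclohex-1-en-1-yl]-5-methylhepta-2,4-dien-6-yn-1-yl}triphenylphosphonium bromide | CC1=C(C#C/C(C)=C/C=C/C[P+](c2ccccc2)(c2ccccc2)c2ccccc2)C(C)(C)C[C@H](O[Si](C)(C)C(C)(C)C)C1.[Br-]
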